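**Retrosynthetic overview**
1. Target 21 is cut once, across the cyclohexene: an intermolecular [4+2] between dienyl-chalcone 20 (diene) and prenyl-chalcone 10 (dienophile), run by an endo-selective Diels–Alderase. This last step forms the only new ring and all three stereocentres.
2. Dienophile 10 comes from a Claisen–Schmidt condensation of aldehyde 2 with prenylated acetophenone 8; the prenyl group is put in by directed ortho-metalation of the ketal-masked resorcinol 5.
3. Diene 20 comes from deacetylation of 19, which comes from Stille coupling of iodochalcone triacetate 16 with dienylstannane 18; 16 is made by Claisen–Schmidt condensation of 2 with iodoacetophenone 13.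
4. Ring order: the four benzene rings are bought; the methylcyclohexene is formed last.

Assumption: the SMILES is taken as written, so the aroyl ring is 3,5-dihydroxy-4-prenylphenyl (no hydroxyl ortho to the carbonyl) and the ring is the cis,trans (endo) isomer, (1S,5S,6R); a recombinant endo-selective mulberry Diels–Alderase is taken to be available.

**Route**

Step 1
Reactants: 1 4-hydroxybenzaldehyde
Product: 2 4-(methoxymethoxy)benzaldehyde
Conditions: NaH (1.2 equiv), MOMCl (1.2 equiv), DMF, 0 °C → rt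
Reagents that add atoms: chloromethyl methyl ether (MOMCl), COCCl
Why: Williamson-type O-alkylation of the phenoxide (MOM protection) keeps the aldehyde neutral and electrophilic for the later base-mediated condensations.

Step 2
Reactants: 3 1-(3,5-dihydroxyphenyl)ethanone
Product: 4 5-(2-methyl-1,3-dioxolan-2-yl)benzene-1,3-diol
Conditions: HOCH2CH2OH (5 equiv), p-TsOH·H2O (2 mol%), toluene, reflux, Dean–Stark; Et3N quench
Reagents that add atoms: ethylene glycol, OCCO
Why: Acid-catalysed ketalisation driven by azeotropic water removal masks the acetyl group against n-BuLi; the meta-hydroxyls do not deactivate the carbonyl.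

Step 3
Reactants: 4 5-(2-methyl-1,3-dioxolan-2-yl)benzene-1,3-diol
Product: 5 2-[3,5-bis(methoxymethoxy)phenyl]-2-methyl-1,3-dioxolane
Conditions: NaH (2.5 equiv), MOMCl (2.5 equiv), DMF, 0 °C → rt
Reagents that add atoms: chloromethyl methyl ether (MOMCl), COCCl
Why: MOM protection of both phenoxides under basic conditions leaves the ketal intact and installs the two directing groups for the next step.

Step 4
Reactants: 5 2-[3,5-bis(methoxymethoxy)phenyl]-2-methyl-1,3-dioxolane
Product: 7 2-[3,5-bis(methoxymethoxy)-4-(3-methylbut-2-en-1-yl)phenyl]-2-methyl-1,3-dioxolane, via 4-lithio arene 6 (not isolated)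
Conditions: n-BuLi (1.2 equiv), THF, 0 °C, 1.5 h; CuI (10 mol%), then prenyl bromide (1.5 equiv), −78 °C → rt
Reagents that add atoms: n-butyllithium, [Li]CCCC (lithium stays in 6 only); prenyl bromide (1-bromo-3-methylbut-2-ene), CC(C)=CCBr
Why: Directed ortho-metalation takes place at the one carbon flanked by both OMOM groups, and the copper-assisted aryl nucleophile is alkylated at the primary carbon of prenyl bromide (SN2).

Step 5
Reactants: 7 2-[3,5-bis(methoxymethoxy)-4-(3-methylbut-2-en-1-yl)phenyl]-2-methyl-1,3-dioxolane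
Product: 8 1-[3,5-bis(methoxymethoxy)-4-(3-methylbut-2-en-1-yl)phenyl]ethanone
Conditions: PPTS (0.2 equiv), acetone/H2O (9:1), 50 °C
Reagents that add atoms: water, O
Why: Mild acid-catalysed ketal hydrolysis cleaves the ketone dioxolane much faster than aryl MOM ethers, and with no free phenol the prenyl group cannot cyclise.

Step 6
Reactants: 8 1-[3,5-bis(methoxymethoxy)-4-(3-methylbut-2-en-1-yl)phenyl]ethanone; 2 4-(methoxymethoxy)benzaldehyde
Product: 9 (E)-1-[3,5-bis(methoxymethoxy)-4-(3-methylbut-2-en-1-yl)phenyl]-3-[4-(methoxymethoxy)phenyl]prop-2-en-1-one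
Conditions: KOH (3 equiv), EtOH/H2O, rt, 24 h
Reagents that add atoms: none
Why: Claisen–Schmidt (crossed aldol) condensation of a methyl ketone with a non-enolisable aldehyde, followed by E1cB dehydration, gives only the E-enone.

Step 7
Reactants: 9 (E)-1-[3,5-bis(methoxymethoxy)-4-(3-methylbut-2-en-1-yl)phenyl]-3-[4-(methoxymethoxy)phenyl]prop-2-en-1-one
Product: 10 (E)-1-[3,5-dihydroxy-4-(3-methylbut-2-en-1-yl)phenyl]-3-(4-hydroxyphenyl)prop-2-en-1-one
Conditions: 3 M aq. HCl/MeOH (1:5), 40 °C, 1–2 h, stopped at full conversion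
Reagents that add atoms: none
Why: Acid-catalysed acetal exchange removes the three MOM groups, and short, mild exposure of the kind used for other prenylated chalcones limits chroman formation.

Step 8
Reactants: 11 1-(2,4-dihydroxyphenyl)ethanone
Product: 12 1-(2,4-dihydroxy-3-iodophenyl)ethanone
Conditions: I2 (0.4 equiv), HIO3 (0.2 equiv), EtOH/H2O, rt → 40 °C
Reagents that add atoms: iodine, II; iodic acid, OI(=O)=O
Why: Electrophilic aromatic iodination with in-situ oxidation of iodide goes to C3, the position ortho to both hydroxyls, which is the established outcome for this acetophenone.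

Step 9
Reactants: 12 1-(2,4-dihydroxy-3-iodophenyl)ethanone
Product: 13 1-[3-iodo-2,4-bis(methoxymethoxy)phenyl]ethanone
Conditions: NaH (2.4 equiv), MOMCl (2.6 equiv), DMF, 0 °C → rt
Reagents that add atoms: chloromethyl methyl ether (MOMCl), COCCl
Why: MOM protection of both phenoxides (the chelated 2-OH needs the strong base) gives a ketone that condenses cleanly under base.

Step 10
Reactants: 13 1-[3-iodo-2,4-bis(methoxymethoxy)phenyl]ethanone; 2 4-(methoxymethoxy)benzaldehyde
Product: 14 (E)-1-[3-iodo-2,4-bis(methoxymethoxy)phenyl]-3-[4-(methoxymethoxy)phenyl]prop-2-en-1-one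
Conditions: KOH (3 equiv), EtOH/H2O, rt, 24 h
Reagents that add atoms: none
Why: Claisen–Schmidt condensation gives the E-chalcone, and the aryl iodide is inert to hydroxide at room temperature.

Step 11
Reactants: 14 (E)-1-[3-iodo-2,4-bis(methoxymethoxy)phenyl]-3-[4-(methoxymethoxy)phenyl]prop-2-en-1-one
Product: 15 (E)-1-(2,4-dihydroxy-3-iodophenyl)-3-(4-hydroxyphenyl)prop-2-en-1-one
Conditions: 3 M aq. HCl/MeOH (1:5), 50 °C, 1 h
Reagents that add atoms: none
Why: Acid-catalysed MOM cleavage is done here, before the acid-labile diene exists, and the short reaction time avoids chalcone-to-flavanone cyclisation.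

Step 12
Reactants: 15 (E)-1-(2,4-dihydroxy-3-iodophenyl)-3-(4-hydroxyphenyl)prop-2-en-1-one
Product: 16 (E)-1-(2,4-diacetoxy-3-iodophenyl)-3-(4-acetoxyphenyl)prop-2-en-1-one
Conditions: Ac2O (4 equiv), pyridine, DMAP (5 mol%), CH2Cl2, 0 °C → rt
Reagents that add atoms: acetic anhydride, CC(=O)OC(C)=O
Why: DMAP-catalysed O-acylation gives acetates that survive neutral Stille conditions and later come off with mild base, which the diene tolerates.

Step 13
Reactants: 17 2-methylbut-1-en-3-yne
Product: 18 tributyl[(1E)-3-methylbuta-1,3-dien-1-yl]stannane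
Conditions: Bu3SnH (1.0 equiv), 17 (1.5 equiv), AIBN (5 mol%), neat, sealed tube, 80 °C
Reagents that add atoms: tributyltin hydride, CCCC[SnH](CCCC)CCCC
Why: Radical-chain hydrostannation adds the stannyl radical to the terminal alkyne carbon, and reversible stannyl-radical addition equilibrates the product to the E-dienylstannane.

Step 14
Reactants: 16 (E)-1-(2,4-diacetoxy-3-iodophenyl)-3-(4-acetoxyphenyl)prop-2-en-1-one; 18 tributyl[(1E)-3-methylbuta-1,3-dien-1-yl]stannane
Product: 19 (E)-1-{2,4-diacetoxy-3-[(1E)-3-methylbuta-1,3-dien-1-yl]phenyl}-3-(4-acetoxyphenyl)prop-2-en-1-one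
Conditions: Pd2(dba)3 (5 mol%), AsPh3 (20 mol%), CuI (10 mol%), DMF, 50 °C, dark
Reagents that add atoms: none
Why: Stille cross-coupling transfers the dienyl group with retention of the E geometry under neutral conditions that leave the acetates and the enone untouched.

Step 15
Reactants: 19 (E)-1-{2,4-diacetoxy-3-[(1E)-3-methylbuta-1,3-dien-1-yl]phenyl}-3-(4-acetoxyphenyl)prop-2-en-1-one
Product: 20 (E)-1-{2,4-dihydroxy-3-[(1E)-3-methylbuta-1,3-dien-1-yl]phenyl}-3-(4-hydroxyphenyl)prop-2-en-1-one
Conditions: K2CO3 (0.5 equiv), MeOH/THF, 0 °C, 30–60 min; pH 6 phosphate buffer, EtOAc extraction; used at once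
Reagents that add atoms: none
Why: Base-catalysed transesterification (methanolysis) of the aryl acetates frees the phenols without acid, which would close the o-hydroxyaryl diene to a chromene.

Step 16
Reactants: 20 (E)-1-{2,4-dihydroxy-3-[(1E)-3-methylbuta-1,3-dien-1-yl]phenyl}-3-(4-hydroxyphenyl)prop-2-en-1-one; 10 (E)-1-[3,5-dihydroxy-4-(3-methylbut-2-en-1-yl)phenyl]-3-(4-hydroxyphenyl)prop-2-en-1-one
Product: 21 (E)-1-{3-[(1S,5S,6R)-6-[3,5-dihydroxy-4-(3-methylbut-2-en-1-yl)benzoyl]-5-(4-hydroxyphenyl)-3-methylcyclohex-2-en-1-yl]-2,4-dihydroxyphenyl}-3-(4-hydroxyphenyl)prop-2-en-1-one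
Conditions: endo-selective Diels–Alderase (FAD-dependent berberine-bridge-enzyme-like [4+2] cyclase of the mulberry MaDA family, ca. 1 mol%), 20 mM Tris-HCl pH 8.0, 5% DMSO, 30–37 °C, 16 h, dark, Ar; 10 in excess (2–3 equiv, recovered), 20 fed in portions
Reagents that add atoms: none
Why: In this enzymatic intermolecular Diels–Alder reaction the Diels–Alderase holds E-diene 20 over one enantioface of E-enone 10 in an endo geometry, so the ring, the ortho regiochemistry and all three stereocentres (aryl/aroyl cis, aroyl/aryl trans, 1S,5S,6R as in the natural cis,trans adducts these enzymes make) are set together under catalyst control with no thermal background at this temperature.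

**Compound list**

1 | 4-hydroxybenzaldehyde | O=Cc1ccc(O)cc1 | starting material
2 | 4-(methoxymethoxy)benzaldehyde | COCOc1ccc(C=O)cc1 | intermediate
3 | 1-(3,5-dihydroxyphenyl)ethanone (3,5-dihydroxyacetophenone) | CC(=O)c1cc(O)cc(O)c1 | starting material
4 | 5-(2-methyl-1,3-dioxolan-2-yl)benzene-1,3-diol | CC1(OCCO1)c1cc(O)cc(O)c1 | intermediate
5 | 2-[3,5-bis(methoxymethoxy)phenyl]-2-methyl-1,3-dioxolane | COCOc1cc(OCOC)cc(c1)C1(C)OCCO1 | intermediate
6 | [2,6-bis(methoxymethoxy)-4-(2-methyl-1,3-dioxolan-2-yl)phenyl]lithium (4-lithio arene, not isolated) | [Li]c1c(OCOC)cc(cc1OCOC)C1(C)OCCO1 | intermediate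
7 | 2-[3,5-bis(methoxymethoxy)-4-(3-methylbut-2-en-1-yl)phenyl]-2-methyl-1,3-dioxolane | CC(C)=CCc1c(OCOC)cc(cc1OCOC)C1(C)OCCO1 | intermediate
8 | 1-[3,5-bis(methoxymethoxy)-4-(3-methylbut-2-en-1-yl)phenyl]ethanone | CC(=O)c1cc(OCOC)c(CC=C(C)C)c(OCOC)c1 | intermediate
9 | (E)-1-[3,5-bis(methoxymethoxy)-4-(3-methylbut-2-en-1-yl)phenyl]-3-[4-(methoxymethoxy)phenyl]prop-2-en-1-one | COCOc1ccc(/C=C/C(=O)c2cc(OCOC)c(CC=C(C)C)c(OCOC)c2)cc1 | intermediate
10 | (E)-1-[3,5-dihydroxy-4-(3-methylbut-2-en-1-yl)phenyl]-3-(4-hydroxyphenyl)prop-2-en-1-one | CC(C)=CCc1c(O)cc(cc1O)C(=O)/C=C/c1ccc(O)cc1 | intermediate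
11 | 1-(2,4-dihydroxyphenyl)ethanone (2,4-dihydroxyacetophenone) | CC(=O)c1ccc(O)cc1O | starting material
12 | 1-(2,4-dihydroxy-3-iodophenyl)ethanone | CC(=O)c1ccc(O)c(I)c1O | intermediate
13 | 1-[3-iodo-2,4-bis(methoxymethoxy)phenyl]ethanone | CC(=O)c1ccc(OCOC)c(I)c1OCOC | intermediate
14 | (E)-1-[3-iodo-2,4-bis(methoxymethoxy)phenyl]-3-[4-(methoxymethoxy)phenyl]prop-2-en-1-one | COCOc1ccc(/C=C/C(=O)c2ccc(OCOC)c(I)c2OCOC)cc1 | intermediate
15 | (E)-1-(2,4-dihydroxy-3-iodophenyl)-3-(4-hydroxyphenyl)prop-2-en-1-one | O=C(/C=C/c1ccc(O)cc1)c1ccc(O)c(I)c1O | intermediate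
16 | (E)-1-(2,4-diacetoxy-3-iodophenyl)-3-(4-acetoxyphenyl)prop-2-en-1-one | CC(=O)Oc1ccc(/C=C/C(=O)c2ccc(OC(C)=O)c(I)c2OC(C)=O)cc1 | intermediate
17 | 2-methylbut-1-en-3-yne | C#CC(C)=C | starting material
18 | tributyl[(1E)-3-methylbuta-1,3-dien-1-yl]stannane | CCCC[Sn](CCCC)(CCCC)/C=C/C(C)=C | intermediate
19 | (E)-1-{2,4-diacetoxy-3-[(1E)-3-methylbuta-1,3-dien-1-yl]phenyl}-3-(4-acetoxyphenyl)prop-2-en-1-one | CC(=O)Oc1ccc(/C=C/C(=O)c2ccc(OC(C)=O)c(/C=C/C(C)=C)c2OC(C)=O)cc1 | intermediate
20 | (E)-1-{2,4-dihydroxy-3-[(1E)-3-methylbuta-1,3-dien-1-yl]phenyl}-3-(4-hydroxyphenyl)prop-2-en-1-one | CC(=C)/C=C/c1c(O)ccc(C(=O)/C=C/c2ccc(O)cc2)c1O | intermediate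
21 | (E)-1-{3-[(1S,5S,6R)-6-[3,5-dihydroxy-4-(3-methylbut-2-en-1-yl)benzoyl]-5-(4-hydroxyphenyl)-3-methylcyclohex-2-en-1-yl]-2,4-dihydroxyphenyl}-3-(4-hydroxyphenyl)prop-2-en-1-one | CC(C)=CCc1c(O)cc(C(=O)[C@H]2[C@@H](c3c(O)ccc(C(=O)/C=C/c4ccc(O)cc4)c3O)C=C(C)C[C@@H]2c2ccc(O)cc2)cc1O | target

**Totals**

Total step count: 16.
Longest linear sequence: 8 steps (11 → 12 → 13 → 14 → 15 → 16 → 19 → 20 → 21; steps 8, 9, 10, 11, 12, 14, 15, 16).

**Three steps most likely to fail**

Step 16 is the weakest step. Dienophile 10 lacks the hydrogen-bonded ortho-hydroxy enone of the chalcones that mulberry Diels–Alderases normally take, so acceptance by the enzyme is unproven and turnover may be poor. Diene 20 also carries such an enone and can dimerise through it; the excess of 10 and the slow feed of 20 are there to limit this. The fallback sets out from 10 and 19 and comes back at 21. Compound 10 is peracetylated (Ac2O, pyridine, DMAP) to (E)-1-[3,5-diacetoxy-4-(3-methylbut-2-en-1-yl)phenyl]-3-(4-acetoxyphenyl)prop-2-en-1-one F1. F1 and 19 are then heated without catalyst (toluene, BHT, 150 °C, sealed tube) in a thermal Diels–Alder reaction. The cis,trans (endo) adduct is separated from the all-trans (exo) isomer on silica and the racemate is resolved by preparative chiral-phase HPLC, which gives the (1S,5S,6R)-hexa-O-acetate of 21 F2. K2CO3 in MeOH at 0 °C then gives 21. This fallback gives up catalytic asymmetric induction for a resolution.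

Step 14 is the second risk. The iodide of 16 sits between two ortho acetoxy groups, and the stannane 18 carries some Z isomer and tin residues. The fallback sets out from 16 and comes back at 19. A Heck reaction of 16 with 2-methylbut-3-en-2-ol (Pd(OAc)2, n-Bu4NCl, NaHCO3, DMF, 60 °C) gives (E)-1-{2,4-diacetoxy-3-[(1E)-3-hydroxy-3-methylbut-1-en-1-yl]phenyl}-3-(4-acetoxyphenyl)prop-2-en-1-one F3. Dehydration of this tertiary allylic alcohol with Burgess reagent (toluene, 50 °C) can only eliminate towards a methyl group and so gives diene 19 with the E geometry already fixed by the Heck step.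

Step 7 is the third risk. Once the MOM groups fall, the prenyl group lies between two free phenols and can close to a 2,2-dimethylchroman under acid. The fallback sets out from 5 and comes back at 10, and carries an allyl group through the acid step instead. Lithiation of 5 as in step 4 (through 6) and quenching with allyl bromide gives 2-[4-allyl-3,5-bis(methoxymethoxy)phenyl]-2-methyl-1,3-dioxolane F4. PPTS in wet acetone gives 1-[4-allyl-3,5-bis(methoxymethoxy)phenyl]ethanone F5. Claisen–Schmidt condensation with 2 gives (E)-1-[4-allyl-3,5-bis(methoxymethoxy)phenyl]-3-[4-(methoxymethoxy)phenyl]prop-2-en-1-one F6. HCl in MeOH gives (E)-1-(4-allyl-3,5-dihydroxyphenyl)-3-(4-hydroxyphenyl)prop-2-en-1-one F7, whose monosubstituted alkene is not protonated under these conditions. Olefin cross-metathesis with 2-methyl-2-butene (Grubbs second-generation catalyst, CH2Cl2, 40 °C) then turns allyl into prenyl and gives 10; the β-aryl enone is inert to the catalyst.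

**Further compounds**

F1 | step 16 | (E)-1-[3,5-diacetoxy-4-(3-methylbut-2-en-1-yl)phenyl]-3-(4-acetoxyphenyl)prop-2-en-1-one | CC(C)=CCc1c(OC(C)=O)cc(cc1OC(C)=O)C(=O)/C=C/c1ccc(OC(C)=O)cc1
F2 | step 16 | (1S,5S,6R)-hexa-O-acetate of 21 (formed as the racemate, this enantiomer taken by chiral HPLC) | CC(C)=CCc1c(OC(C)=O)cc(C(=O)[C@H]2[C@@H](c3c(OC(C)=O)ccc(C(=O)/C=C/c4ccc(OC(C)=O)cc4)c3OC(C)=O)C=C(C)C[C@@H]2c2ccc(OC(C)=O)cc2)cc1OC(C)=O
F3 | step 14 | (E)-1-{2,4-diacetoxy-3-[(1E)-3-hydroxy-3-methylbut-1-en-1-yl]phenyl}-3-(4-acetoxyphenyl)prop-2-en-1-one | CC(=O)Oc1ccc(/C=C/C(=O)c2ccc(OC(C)=O)c(/C=C/C(C)(C)O)c2OC(C)=O)cc1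
F4 | step 7 | 2-[4-allyl-3,5-bis(methoxymethoxy)phenyl]-2-methyl-1,3-dioxolane | C=CCc1c(OCOC)cc(cc1OCOC)C1(C)OCCO1
F5 | step 7 | 1-[4-allyl-3,5-bis(methoxymethoxy)phenyl]ethanone | CC(=O)c1cc(OCOC)c(CC=C)c(OCOC)c1
F6 | step 7 | (E)-1-[4-allyl-3,5-bis(methoxymethoxy)phenyl]-3-[4-(methoxymethoxy)phenyl]prop-2-en-1-one | COCOc1ccc(/C=C/C(=O)c2cc(OCOC)c(CC=C)c(OCOC)c2)cc1
F7 | step 7 | (E)-1-(4-allyl-3,5-dihydroxyphenyl)-3-(4-hydroxyphenyl)prop-2-en-1-one | C=CCc1c(O)cc(cc1O)C(=O)/C=C/c1ccc(O)cc1
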